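**Assumption:** the target has no stereocentre (it is achiral), so no stereocontrol is needed; compounds 1 and 3 are taken as commercially available.

**Retrosynthetic overview**
- Target 6 is reached by N-Boc removal from 5.
- Key disconnection: the pyrrole C3(sp2)–C1'(sp3) bond of 5, made by B-alkyl Suzuki–Miyaura coupling of bromopyrrole 2 with B-nonadecyl-9-BBN 4 (from nonadec-1-ene 3).
- 2 comes from methyl 3-bromo-1H-pyrrole-2-carboxylate 1 by N-Boc protection, which guards against hydrodebromination of the NH-bromopyrrole in the coupling.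
- No ring is formed; the pyrrole is bought intact.

**Route**

Step 1
Reactants: 1 methyl 3-bromo-1H-pyrrole-2-carboxylate
Product: 2 1-tert-butyl 2-methyl 3-bromo-1H-pyrrole-1,2-dicarboxylate
Conditions: Boc2O (1.3 equiv), DMAP (0.1 equiv), MeCN, rt
Reagents that add atoms: di-tert-butyl dicarbonate (Boc2O), CC(C)(C)OC(=O)OC(=O)OC(C)(C)C
Why: DMAP-catalysed N-acylation (Boc protection) of the acidic pyrrole NH, which stops pyrrolide formation under the basic coupling conditions and makes the C–Br bond more electron-poor for oxidative addition.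

Step 2
Reactants: 3 nonadec-1-ene; 2 1-tert-butyl 2-methyl 3-bromo-1H-pyrrole-1,2-dicarboxylate
Product: 5 1-tert-butyl 2-methyl 3-nonadecyl-1H-pyrrole-1,2-dicarboxylate, via B-nonadecyl-9-BBN 4 (not isolated)
Conditions: 3 (1.5 equiv), 9-BBN (1.4 equiv B–H), THF, 0 °C to rt; then 2, Pd(OAc)2 (3 mol%), SPhos (6 mol%), K3PO4·H2O (3 equiv), THF, 45 °C
Reagents that add atoms: none
Why: anti-Markovnikov hydroboration gives the primary alkylborane, whose primary alkyl group transfers selectively in a B-alkyl Suzuki–Miyaura coupling with the activated heteroaryl bromide, the bulky biarylphosphine favouring reductive elimination over β-hydride elimination.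

Step 3
Reactants: 5 1-tert-butyl 2-methyl 3-nonadecyl-1H-pyrrole-1,2-dicarboxylate
Product: 6 methyl 3-nonadecyl-1H-pyrrole-2-carboxylate
Conditions: NaOMe (0.2 equiv), MeOH/THF 1:1, rt
Reagents that add atoms: none
Why: methoxide-catalysed methanolysis (transacylation) of the activated N-acylpyrrole carbamate expels the stabilised 2-acylpyrrolide, while the methyl ester only undergoes degenerate exchange in methanol.

**Compound list**
1 | methyl 3-bromo-1H-pyrrole-2-carboxylate | COC(=O)c1[nH]ccc1Br | starting material
2 | 1-tert-butyl 2-methyl 3-bromo-1H-pyrrole-1,2-dicarboxylate | COC(=O)c1c(Br)ccn1C(=O)OC(C)(C)C | intermediate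
3 | nonadec-1-ene | CCCCCCCCCCCCCCCCCC=C | starting material
4 | 9-nonadecyl-9-borabicyclo[3.3.1]nonane (B-nonadecyl-9-BBN) | CCCCCCCCCCCCCCCCCCCB1C2CCCC1CCC2 | intermediate
5 | 1-tert-butyl 2-methyl 3-nonadecyl-1H-pyrrole-1,2-dicarboxylate | CCCCCCCCCCCCCCCCCCCc1ccn(C(=O)OC(C)(C)C)c1C(=O)OC | intermediate
6 | methyl 3-nonadecyl-1H-pyrrole-2-carboxylate | CCCCCCCCCCCCCCCCCCCc1cc[nH]c1C(=O)OC | target

**Totals**
Total step count: 3. Longest linear sequence: 3 (1 → 2 → 5 → 6).

**Steps most likely to fail, with fallbacks**

Step 2 is the riskiest. The sp3–sp2 coupling can lose out to hydrodebromination, β-hydride elimination or early Boc loss. The fallback sets out from 3, with 2 as partner, and comes back at 5. Cross-metathesis of 3 with vinylboronic acid pinacol ester (Grubbs II, CH2Cl2, 40 °C) gives (E)-4,4,5,5-tetramethyl-2-(nonadec-1-en-1-yl)-1,3,2-dioxaborolane F1. An sp2–sp2 Suzuki coupling of this boronate with 2 (Pd(dppf)Cl2, K3PO4, dioxane/H2O, 70 °C) gives 1-tert-butyl 2-methyl 3-[(E)-nonadec-1-en-1-yl]-1H-pyrrole-1,2-dicarboxylate F2. Hydrogenation of the side-chain alkene (H2 1 atm, Pd/C, EtOAc, rt) then delivers 5.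

Step 3 is second. The waxy substrate may react sluggishly in methanol, leaving incomplete deprotection. The fallback sets out from 5 and comes back at 6. Global saponification (LiOH, THF/MeOH/H2O, 60 °C, then mild acidification) removes both the Boc group and the methyl ester to give 3-nonadecyl-1H-pyrrole-2-carboxylic acid F3. This acid is re-esterified O-selectively with trimethylsilyldiazomethane (toluene/MeOH, 0 °C to rt), which avoids the N-methylation risk of MeI/base, to give 6.

Step 1 is third. The N-Boc pyrrole ester may form incompletely next to the 2-ester or shed Boc on work-up or silica. The fallback drops the protecting-group strategy; it sets out from 1 and comes back directly at 6. Compound 1 is coupled with the in-situ borane 4 using a precatalyst suited to unprotected NH-azoles (XPhos Pd G3, K3PO4 4 equiv, THF/H2O, 60 °C), so steps 1 and 3 are skipped. No new compound arises (F0).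

**Further compounds**
F0 | step 1 | none | none
F1 | step 2 | (E)-4,4,5,5-tetramethyl-2-(nonadec-1-en-1-yl)-1,3,2-dioxaborolane | CCCCCCCCCCCCCCCCC/C=C/B1OC(C)(C)C(C)(C)O1
F2 | step 2 | 1-tert-butyl 2-methyl 3-[(E)-nonadec-1-en-1-yl]-1H-pyrrole-1,2-dicarboxylate | CCCCCCCCCCCCCCCCC/C=C/c1ccn(C(=O)OC(C)(C)C)c1C(=O)OC
F3 | step 3 | 3-nonadecyl-1H-pyrrole-2-carboxylic acid | CCCCCCCCCCCCCCCCCCCc1cc[nH]c1C(=O)O
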